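Ring B (cyclopentane B1–B5: B1 spiro to ring A, B2 = CH–iPr, B5 = pinane C2) is cut at B4–B5. The key step exploits the pinane gem-dimethyl bridge (C6) beside B5: with a temporary ketone at pinane C4, B5 is the β-carbon of a bridged enone open only on the face anti to that bridge. Sensitised irradiation joins B5 to B4 and pinane C3 to B3 of a tethered enol acetate in a crossed [2+2], closing ring B within a bicyclo[2.1.1]hexane and setting B5; retro-aldol later severs B3–C3. The precursor is a 4-substituted apoverbenone whose quaternary malonate B1 carries the (R)-configured B2 side chain; ring A is built last.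

Key step: step 9

Remark on labels: ring B atoms are B1 (spiro carbon shared with ring A), B2 (CH–iPr), B3 and B4 (CH2) and B5 (= pinane C2). Pinane atoms are numbered as in the target (C2 = B5, C4 = carbon of the temporary ketone, C6 = CMe2 bridge). In ring A the ketone carbon between B1 and C–Me is called the methyl-side carbonyl and the ketone carbon between B1 and CMe2 the gem-dimethyl-side carbonyl; the other ring A carbons are called the C–Me, C–OMe and CMe2 carbons.

Remark on the side chain: B2 is α to the B3 carbonyl, so B1–B2–B3 is a 1,4-dicarbonyl array. A malonate conjugate addition to an enone would put one CH2 too many between B2 and the carbonyl, so B1–B2 is made by allylic alkylation and the ketone by Wacker oxidation.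

Remark on the leaving group: the vinylogous thioester is oxidised to the sulfone before the addition–elimination, because the nucleophile is a hindered tertiary malonate.

Assumption: (E)-4-methylpent-2-en-1-ol is taken as a catalogue compound (otherwise one i-Bu2AlH reduction of ethyl (E)-4-methylpent-2-enoate).

Step 1
Reactants: 1 (1R,5S)-(+)-nopinone
Product: 2 (1R,5R)-apoverbenone
Conditions: IBX (2.0 equiv), DMSO/toluene, 70 °C
Reagents that add atoms: none
Why: IBX dehydrogenation of a ketone through its enol can only introduce the C3=C4 double bond because the other α-carbon is a bridgehead, and both bridgehead stereocentres are untouched.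

Step 2
Reactants: 2 (1R,5R)-apoverbenone
Product: 4 (1R,5S)-6,6-dimethyl-4-(phenylsulfanyl)bicyclo[3.1.1]hept-3-en-2-one, via sulfide ketone 3 (not isolated)
Conditions: PhSH (1.0 equiv), Et3N (5 mol%), CH2Cl2, 0 °C; then NCS (1.05 equiv), 0 °C to rt; then Et3N (1.1 equiv)
Reagents that add atoms: thiophenol, Sc1ccccc1
Why: thia-Michael addition (anti to the gem-dimethyl bridge) followed by S-chlorination and loss of HCl (Pummerer-type oxidation) should return the enone as its β-phenylthio derivative, the C4 stereocentre of 3 being erased.

Step 3
Reactants: 4 (1R,5S)-6,6-dimethyl-4-(phenylsulfanyl)bicyclo[3.1.1]hept-3-en-2-one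
Product: 5 (1R,5S)-6,6-dimethyl-4-(phenylsulfonyl)bicyclo[3.1.1]hept-3-en-2-one
Conditions: mCPBA (2.2 equiv), CH2Cl2, 0 °C to rt
Reagents that add atoms: 3-chloroperoxybenzoic acid (mCPBA), OOC(=O)c1cccc(Cl)c1
Why: peracid oxidation of sulfur to the sulfone is much faster than epoxidation of the electron-poor enone and makes the β-carbon a strong acceptor with a good leaving group.

Step 4
Reactants: 6 (E)-4-methylpent-2-en-1-ol
Product: 7 methyl (E)-4-methylpent-2-en-1-yl carbonate
Conditions: ClCO2Me (1.2 equiv), pyridine (1.5 equiv), CH2Cl2, 0 °C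
Reagents that add atoms: methyl chloroformate, COC(=O)Cl
Why: O-acylation of a primary allylic alcohol gives the linear carbonate that iridium allyl chemistry requires.

Step 5
Reactants: 7 methyl (E)-4-methylpent-2-en-1-yl carbonate; 8 dimethyl malonate
Product: 9 dimethyl 2-[(3S)-4-methylpent-1-en-3-yl]propanedioate
Conditions: [Ir(cod)Cl]2 (2 mol%), phosphoramidite from BINOL and bis(1-phenylethyl)amine (4 mol%; the enantiomer that gives (S)-9), 1,5,7-triazabicyclo[4.4.0]dec-5-ene (8 mol%), THF, rt to 40 °C
Reagents that add atoms: none
Why: iridium-catalysed asymmetric allylic alkylation (Helmchen–Hartwig type) directs the malonate to the substituted allyl terminus, giving the branched product, and the ligand sets B2; a lower branched-to-linear preference than for aryl substrates is expected for the isopropyl group.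

Step 6
Reactants: 9 dimethyl 2-[(3S)-4-methylpent-1-en-3-yl]propanedioate
Product: 10 dimethyl 2-[(3R)-2-methyl-4-oxopentan-3-yl]propanedioate
Conditions: PdCl2 (10 mol%), CuCl (1.0 equiv), O2 (1 atm), DMF/H2O 7:1, rt
Reagents that add atoms: water, O
Why: Tsuji–Wacker oxidation (Markovnikov hydroxypalladation, β-hydride elimination) should convert the terminal alkene into the methyl ketone under near-neutral conditions that leave B2 untouched (S becomes R only through the change in priorities).

Step 7
Reactants: 10 dimethyl 2-[(3R)-2-methyl-4-oxopentan-3-yl]propanedioate; 5 (1R,5S)-6,6-dimethyl-4-(phenylsulfonyl)bicyclo[3.1.1]hept-3-en-2-one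
Product: 11 dimethyl 2-[(1S,5R)-6,6-dimethyl-4-oxobicyclo[3.1.1]hept-2-en-2-yl]-2-[(3R)-2-methyl-4-oxopentan-3-yl]propanedioate
Conditions: NaH (1.0 equiv), THF, 0 °C; then 5, DMF, 0 to 40 °C
Reagents that add atoms: none
Why: conjugate addition–elimination (vinylic substitution) of the malonate anion at the sulfonyl-bearing β-carbon, followed by irreversible loss of sulfinate, restores the enone; with one equivalent of base only the malonate C–H is ionised, so B2 keeps its configuration and no new stereocentre arises.

Step 8
Reactants: 11 dimethyl 2-[(1S,5R)-6,6-dimethyl-4-oxobicyclo[3.1.1]hept-2-en-2-yl]-2-[(3R)-2-methyl-4-oxopentan-3-yl]propanedioate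
Product: 12 dimethyl 2-[(3R)-2-acetoxy-4-methylpent-1-en-3-yl]-2-[(1S,5R)-6,6-dimethyl-4-oxobicyclo[3.1.1]hept-2-en-2-yl]propanedioate
Conditions: LiN(SiMe3)2 (1.1 equiv), THF, −78 °C; then Ac2O (1.5 equiv), −78 to −40 °C
Reagents that add atoms: acetic anhydride, CC(=O)OC(C)=O
Why: kinetic deprotonation occurs at the methyl group (B2–H is buried between the quaternary B1 and the isopropyl group, and the enone has only bridgehead hydrogens), and O-acylation of the lithium enolate at low temperature (House procedure) gives the terminal enol acetate before the enolate can add to the enone.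

Step 9
Reactants: 12 dimethyl 2-[(3R)-2-acetoxy-4-methylpent-1-en-3-yl]-2-[(1S,5R)-6,6-dimethyl-4-oxobicyclo[3.1.1]hept-2-en-2-yl]propanedioate
Product: 13 crossed photoadduct (β-acetoxy ketone with a bicyclo[2.1.1]hexane core: bridgeheads B5 and B3, bridges B1–B2, B4 and pinane C3)
Conditions: hν (medium-pressure Hg lamp, Pyrex, λ > 290 nm), acetone (solvent and triplet sensitiser), 0.01 M, Ar, 0 °C
Reagents that add atoms: none
Why: Triplet energy transfer from acetone gives the enone triplet, whose β-carbon B5 bonds to the terminal carbon B4 of the enol acetate through a five-membered transition state (5-exo closure of ring B, rule of five), leaving a 1,4-biradical (α-keto radical at pinane C3, α-acetoxy tertiary radical at B3) that after spin inversion recombines to the cyclobutane (four-membered closure B3–C3) and so completes the bicyclo[2.1.1]hexane. The closest known reaction type is the crossed intramolecular enone–alkene [2+2] photocycloaddition of 1,5-dienes, here in its de Mayo variant with an enol ester. B5 is set by the gem-dimethyl bridge, whose inner methyl blocks one face of the enone so that B4 enters anti to it and B1 is pushed syn; pinane C3 follows because the cyclobutane can only be cis-fused on that same face, B3 is fixed by the geometry of the bridged ring, and B2 is carried through unchanged. The step needs crossed regiochemistry, which the two-atom tether (B1, B2) and the better stabilised biradical enforce, and it needs the cycloaddition to outrun the 1,3-shift of the cyclobutane bond known for verbenone-type enones. Sensitisation is meant to keep the enone out of its excited singlet state, and the quaternary malonate carbon B1 holds the alkene close to B5 (Thorpe–Ingold effect), so ring closure should be faster than that rearrangement.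

Step 10
Reactants: 13 crossed photoadduct
Product: 15 diketone diester (cyclopentanone with B3 = C=O spiro-linked at B5 to the pinan-4-one), via cage alcohol 14 (not isolated)
Conditions: K2CO3 (0.3 equiv), MeOH, 0 °C; AcOH quench
Reagents that add atoms: none
Why: methanolysis frees the bridgehead alkoxide, which undergoes strain-driven retro-aldol cleavage (de Mayo fragmentation) of B3–C3, the only bond that is β to the C4 carbonyl and can break; the cold, brief treatment with substoichiometric base is chosen to avoid B2 epimerisation and retro-Michael opening of the congested 1,5-diketone at B1–B5.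

Step 11
Reactants: 15 diketone diester
Product: 17 keto diester (B3 ketone only; pinane C4 = CH2), via C4 tosylhydrazone 16 (not isolated)
Conditions: TsNHNH2 (1.05 equiv), PPTS (5 mol%), THF, rt, 4 Å MS; then catecholborane (2.2 equiv), CHCl3, 0 °C; NaOAc·3H2O, 50 °C
Reagents that add atoms: none
Why: condensation should select the nopinone-type carbonyl, open on its face anti to the gem-dimethyl bridge, over the cyclopentanone that bears an α-isopropyl group between two quaternary carbons; Kabalka reduction of the tosylhydrazone (hydride addition, loss of sulfinate, diazene to N2) then gives the methylene without strong base.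

Step 12
Reactants: 17 keto diester
Product: 19 lactone ester (2-oxabicyclo[2.2.1]heptan-3-one joining the B3 oxygen to the ester carbonyl on B1 that lies cis to the isopropyl group), via hydroxy diester 18 (not isolated)
Conditions: LiBH(s-Bu)3 (1.5 equiv), THF, −78 to −40 °C; aq. NH4Cl; then TsOH·H2O (10 mol%), toluene, 80 °C, 5 Å MS
Reagents that add atoms: none
Why: the bulky hydride attacks the cyclopentanone anti to the adjacent isopropyl group, so B3–OH ends up cis to it, and acid-catalysed lactonisation with removal of methanol can engage only the ester on that face; this makes B1 a stereocentre and tags the carbonyl that becomes the methyl-side carbonyl of ring A.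

Step 13
Reactants: 19 lactone ester; 20 2-methylpentan-3-one
Product: 22 hydroxy trione (ring A closed; drawn as the triketone, present as an enol), via acyclic diketone 21 (not isolated)
Conditions: 20 (3 equiv), LiN(i-Pr)2 (3 equiv), THF, −78 °C; add 19, −78 to 0 °C; then LiN(i-Pr)2 (3 equiv), 0 °C to rt; aq. HCl
Reagents that add atoms: none
Why: Claisen acylation of the kinetic ethyl-side enolate by the strained, non-enolisable lactone joins the methyl-side carbonyl to the C–Me carbon, and the dianion of the resulting β-diketone (deprotonated at the isopropyl carbon) closes onto the remaining ester (Dieckmann C-acylation, as in syncarpic acid-type triones) to join the CMe2 carbon to the gem-dimethyl-side carbonyl, driven by the acidic cyclic 1,3-dione; the lactone tag fixes B1 with the methyl-side carbonyl cis to the isopropyl group.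

Step 14
Reactants: 22 hydroxy trione
Product: 23 hydroxy methyl enol ether (ring A as in the target; B3–OH)
Conditions: Me2SO4 (1.2 equiv), K2CO3 (1.5 equiv), acetone, rt
Reagents that add atoms: dimethyl sulfate, COS(=O)(=O)OC
Why: O-alkylation of the dione enolate with a hard electrophile should occur at the oxygen on the carbon next to CMe2, which has no other bulky neighbour, and not at the oxygen of the methyl-side carbonyl, which is screened by the spiro centre and the cis isopropyl group and hydrogen-bonded to B3–OH.

Step 15
Reactants: 23 hydroxy methyl enol ether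
Product: 24 B3 imidazole-1-carbothioate of 23
Conditions: 1,1'-thiocarbonyldiimidazole (2 equiv), DMAP (0.2 equiv), toluene, 90 °C
Reagents that add atoms: 1,1'-thiocarbonyldiimidazole, S=C(n1ccnc1)n1ccnc1
Why: neutral thioacylation of the secondary alcohol (first half of a Barton–McCombie deoxygenation) avoids an alkoxide that could open the neighbouring non-enolisable 1,3-diketone by retro-Claisen attack.

Step 16
Reactants: 24 B3 imidazole-1-carbothioate
Product: 25 target CNP0307059.1
Conditions: Bu3SnH (2 equiv), AIBN (0.2 equiv), toluene, 100 °C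
Reagents that add atoms: none
Why: Barton–McCombie radical deoxygenation replaces the B3 oxygen by hydrogen; B3 ceases to be a stereocentre and the tetrasubstituted vinylogous ester of ring A is not expected to react.

Compound list
1 | (1R,5S)-6,6-dimethylbicyclo[3.1.1]heptan-2-one, (+)-nopinone | O=C1CC[C@H]2C[C@@H]1C2(C)C | starting material
2 | (1R,5R)-6,6-dimethylbicyclo[3.1.1]hept-3-en-2-one, apoverbenone | O=C1C=C[C@H]2C[C@@H]1C2(C)C | intermediate
3 | (1R,4R,5S)-6,6-dimethyl-4-(phenylsulfanyl)bicyclo[3.1.1]heptan-2-one | O=C1C[C@@H](Sc3ccccc3)[C@H]2C[C@@H]1C2(C)C | intermediate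
4 | (1R,5S)-6,6-dimethyl-4-(phenylsulfanyl)bicyclo[3.1.1]hept-3-en-2-one | O=C1C=C(Sc3ccccc3)[C@H]2C[C@@H]1C2(C)C | intermediate
5 | (1R,5S)-6,6-dimethyl-4-(phenylsulfonyl)bicyclo[3.1.1]hept-3-en-2-one | O=C1C=C(S(=O)(=O)c3ccccc3)[C@H]2C[C@@H]1C2(C)C | intermediate
6 | (E)-4-methylpent-2-en-1-ol | CC(C)/C=C/CO | starting material
7 | methyl (E)-4-methylpent-2-en-1-yl carbonate | CC(C)/C=C/COC(=O)OC | intermediate
8 | dimethyl malonate | COC(=O)CC(=O)OC | starting material
9 | dimethyl 2-[(3S)-4-methylpent-1-en-3-yl]propanedioate | C=C[C@H](C(C)C)C(C(=O)OC)C(=O)OC | intermediate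
10 | dimethyl 2-[(3R)-2-methyl-4-oxopentan-3-yl]propanedioate | CC(=O)[C@H](C(C)C)C(C(=O)OC)C(=O)OC | intermediate
11 | dimethyl 2-[(1S,5R)-6,6-dimethyl-4-oxobicyclo[3.1.1]hept-2-en-2-yl]-2-[(3R)-2-methyl-4-oxopentan-3-yl]propanedioate | CC(=O)[C@H](C(C)C)C(C(=O)OC)(C(=O)OC)C1=CC(=O)[C@@H]2C[C@H]1C2(C)C | intermediate
12 | dimethyl 2-[(3R)-2-acetoxy-4-methylpent-1-en-3-yl]-2-[(1S,5R)-6,6-dimethyl-4-oxobicyclo[3.1.1]hept-2-en-2-yl]propanedioate (photosubstrate) | C=C(OC(C)=O)[C@H](C(C)C)C(C(=O)OC)(C(=O)OC)C1=CC(=O)[C@@H]2C[C@H]1C2(C)C | intermediate
13 | crossed photoadduct: bicyclo[2.1.1]hexane (bridgeheads B5, B3) fused to the pinan-4-one; B3–OAc, B1(CO2Me)2, B2–iPr on the side of the C3 bridge, B4 anti to the gem-dimethyl bridge | COC(=O)C1(C(=O)OC)[C@@H](C(C)C)[C@]2(OC(C)=O)C[C@@]13[C@H]2C(=O)[C@@H]4C[C@H]3C4(C)C | intermediate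
14 | cage alcohol: 13 with B3–OH in place of B3–OAc | COC(=O)C1(C(=O)OC)[C@@H](C(C)C)[C@]2(O)C[C@@]13[C@H]2C(=O)[C@@H]4C[C@H]3C4(C)C | intermediate
15 | diketone diester: ring B with B1(CO2Me)2, B2–iPr, B3 = C=O, B5 spiro to pinan-4-one (B4 anti to the gem-dimethyl bridge, iPr cis to pinane C3) | COC(=O)C1(C(=O)OC)[C@@H](C(C)C)C(=O)C[C@@]12CC(=O)[C@@H]3C[C@H]2C3(C)C | intermediate
16 | 15 as its pinane C4 tosylhydrazone | COC(=O)C1(C(=O)OC)[C@@H](C(C)C)C(=O)C[C@@]12CC(=NNS(=O)(=O)c4ccc(C)cc4)[C@@H]3C[C@H]2C3(C)C | intermediate
17 | keto diester: 15 with pinane C4 = CH2 | COC(=O)C1(C(=O)OC)[C@@H](C(C)C)C(=O)C[C@@]12CC[C@@H]3C[C@H]2C3(C)C | intermediate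
18 | hydroxy diester: 17 with B3–OH cis to the isopropyl group | COC(=O)C1(C(=O)OC)[C@@H](C(C)C)[C@@H](O)C[C@@]12CC[C@@H]3C[C@H]2C3(C)C | intermediate
19 | lactone ester: lactone from the B3 oxygen to the B1 carbonyl on the isopropyl face (future methyl-side carbonyl), CO2Me on the other face (future gem-dimethyl-side carbonyl) | COC(=O)[C@@]12[C@@H](C(C)C)[C@@H](OC1=O)C[C@@]23CC[C@@H]4C[C@H]3C4(C)C | intermediate
20 | 2-methylpentan-3-one | CCC(=O)C(C)C | starting material
21 | acyclic diketone: B1 bears CO2Me (trans to iPr) and C(=O)CH(CH3)C(=O)CH(CH3)2 (cis to iPr); B3–OH | COC(=O)[C@]1(C(=O)C(C)C(=O)C(C)C)[C@@H](C(C)C)[C@@H](O)C[C@@]12CC[C@@H]3C[C@H]2C3(C)C | intermediate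
22 | hydroxy trione: ring A closed (three ketone carbons, CH–Me between two of them, CMe2 between the other pair), B3–OH | O=C1C(C)C(=O)[C@@]2(C(=O)C1(C)C)[C@@H](C(C)C)[C@@H](O)C[C@@]21CC[C@@H]2C[C@H]1C2(C)C | intermediate
23 | hydroxy methyl enol ether: target with B3–OH cis to the isopropyl group | COC1=C(C)C(=O)[C@@]2(C(=O)C1(C)C)[C@@H](C(C)C)[C@@H](O)C[C@@]21CC[C@@H]2C[C@H]1C2(C)C | intermediate
24 | B3 imidazole-1-carbothioate of 23 | COC1=C(C)C(=O)[C@@]2(C(=O)C1(C)C)[C@@H](C(C)C)[C@@H](OC(=S)n3ccnc3)C[C@@]21CC[C@@H]2C[C@H]1C2(C)C | intermediate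
25 | CNP0307059.1 | COC1=C(C)C(=O)[C@@]2(C(=O)C1(C)C)[C@@H](C(C)C)CC[C@@]21CC[C@@H]2C[C@H]1C2(C)C | target

Total step count: 16. Longest linear sequence: 13 steps (1 or 6 to 25).

Steps most likely to fail

Step 9. The excited enone may rearrange by the 1,3-shift of its cyclobutane bond, or the first-formed biradical may revert, faster than the ring closes. The fallback makes the same B4–B5 bond in the ground state and sets out from 11. Kinetic enolisation with in situ silylation (LiN(SiMe3)2, Me3SiCl, THF, −78 °C) should give the terminal silyl enol ether F1. TiCl4 (CH2Cl2, −78 °C) should then promote an intramolecular Mukaiyama–Michael addition (5-exo) of its CH2 terminus to the enone β-carbon B5, again anti to the gem-dimethyl bridge. Aqueous work-up of the titanium enolate gives diketone 15, where the route resumes (steps 8 to 10 are skipped).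

Step 13. The enolate may fail to add to the crowded lactone carbonyl and be recovered as ketone, or it may attack the methyl ester instead, or the ring closure may go through oxygen instead of carbon. The fallback sets out from 19; it makes the bond from the methyl-side carbonyl to the C–Me carbon with an organolithium and the next ring A bond by enolate acylation. EtLi (1.1 equiv, THF, −78 °C) adds once to the strained lactone and gives the hydroxy ethyl ketone F2 on work-up. Its dianion (LiN(i-Pr)2, 3.3 equiv to allow for the acidic product) is C-acylated with N-methoxy-N-methylisobutyramide to give diketone 21, which is cyclised with LiN(i-Pr)2 as in the second half of step 13 to reach 22.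

Step 11. The condensation may lose chemoselectivity (both carbonyl groups or the cyclopentanone reacting), or the borane may partly reduce the cyclopentanone. The fallback sets out from 15 and masks B3 before the pinane ketone is removed. Excess LiBH(s-Bu)3 (3 equiv, THF, −78 to 0 °C) reduces both ketones to the diol diester F3, drawn with the C4 hydroxyl syn to the gem-dimethyl bridge; this configuration is of no consequence because the carbinol is re-oxidised. TsOH in toluene should lactonise only B3–OH and give the hydroxy lactone F4. The C4 hydroxyl should stay free because B1 stands on the gem-dimethyl face of the pinane, so a bridge from the C4 oxygen to an ester would have to pass through the space of the inner methyl group. Dess–Martin periodinane re-oxidises the C4 carbinol to the keto lactone F5, now the only ketone. TsNHNH2 followed by catecholborane and NaOAc·3H2O, through the tosylhydrazone F6, gives lactone ester 19, where the route resumes (step 12 is skipped).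

Further compounds
F1 | step 9 | trimethylsilyl enol ether of 11 (terminal, CH2=C(OSiMe3)–) | C=C(O[Si](C)(C)C)[C@H](C(C)C)C(C(=O)OC)(C(=O)OC)C1=CC(=O)[C@@H]2C[C@H]1C2(C)C
F2 | step 13 | hydroxy ethyl ketone: B1 bears CO2Me and C(=O)CH2CH3 (cis to iPr); B3–OH | COC(=O)[C@]1(C(=O)CC)[C@@H](C(C)C)[C@@H](O)C[C@@]12CC[C@@H]3C[C@H]2C3(C)C
F3 | step 11 | diol diester: 15 with B3–OH (cis to iPr) and pinane C4–OH (syn to the gem-dimethyl bridge) | COC(=O)C1(C(=O)OC)[C@@H](C(C)C)[C@@H](O)C[C@@]12C[C@@H](O)[C@@H]3C[C@H]2C3(C)C
F4 | step 11 | hydroxy lactone: 19 with pinane C4–OH | COC(=O)[C@@]12[C@@H](C(C)C)[C@@H](OC1=O)C[C@@]23C[C@@H](O)[C@@H]4C[C@H]3C4(C)C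
F5 | step 11 | keto lactone: 19 with pinane C4 = C=O | COC(=O)[C@@]12[C@@H](C(C)C)[C@@H](OC1=O)C[C@@]23CC(=O)[C@@H]4C[C@H]3C4(C)C
F6 | step 11 | tosylhydrazone of F5 | COC(=O)[C@@]12[C@@H](C(C)C)[C@@H](OC1=O)C[C@@]23CC(=NNS(=O)(=O)c5ccc(C)cc5)[C@@H]4C[C@H]3C4(C)C
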